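The amounts in these flasks can be counted: J, Q and Z add up to the J charged, each Q holds one X, and each Z holds two. X displaces D from J to give Q and from Q to give Z, and free D is proposed to leave as G.

all flasks: J 0.10 M

| flask | X | D | remark | time |
|---|---|---|---|---|
| violet | 0.59 equiv | 0.50 equiv | run made earlier |  |
| red | 1.4 equiv | 0.50 equiv | run made earlier |  |
| epsilon | 1.20 equiv | 0.500 equiv |  | 2.0 h |
| beta | 0.500 equiv | 0.500 equiv |  | 2.0 h |
| eta | 1.00 equiv | 0.500 equiv |  | 2.0 h |

- violet (time / min: Q / %, Z / %): 30.0: 40, 6; 60.0: 39, 8; 90.0: 44, 8; 120: 47, 7
- red (time / min: Q / %, Z / %): 10.0: 44, 7; 20.0: 53, 13; 50.0: 51, 26; 120: 50, 38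

(readings scatter by 1.5 percentage points)

- steps that have been proposed: J + X <-> D + Q; Q + X <-> D + Z; D -> G

* which of these holds the largest part of the J at the end of epsilon (J / Q / Z)
* which of these holds the largest part of the J at the end of beta (J / Q / Z)
* which of these holds the largest part of the J at the end of eta (J / Q / Z)
* final Q in beta, as a percentage of the J charged

Take beta, charged with 0.500 X per J. With the first exchange by itself and each X taken up, Q stands at 50.0% and J at 50.0%.

The second exchange adds Z. Subtracting one exchange from the other leaves J and Z giving two Q, a step with neither X nor D in it. The last red reading, with J as the remainder, puts the sharing ratio, Q times Q over J times Z, at 5.48; this is the comproportionation constant. The last violet reading gives 6.86, but on a Z of 7% with a scatter of 1.5 percentage points, so the red value is used.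

The loss of D adds the balance. In the violet run, Q + 2Z reaches 61.0% of J at the last reading, against 0.59 equiv of X charged. The count is therefore set equal to the X charged.

In beta, Q is then the X charged less two Z, and J is the remainder. The sharing ratio gives a quadratic in Z, with Z at 5.19%, Q at 39.6% and J at 55.2%, so J leads in beta.

The same balance puts J level with Q at 0.625 X per J, and Q level with Z at 1.37. Beta lies below the first crossing. Eta lies between the two, and so does epsilon, so Q leads in both.

The forecast names Q for epsilon, J for beta and Q for eta, with 40% of Q in beta, noting that “Slow loss of D lets X be consumed fully”.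

Beta ends with J at 55.2%, Q at 39.6% and Z at 5.16%. Epsilon ends with Q largest at 53.2%, and eta with Q largest at 54.1%.

    J + X ⇌ D + Q (K = 0.276, k = 7.04 M⁻¹ min⁻¹)
    Q + X ⇌ D + Z (K = 0.0490, k = 3.35 M⁻¹ min⁻¹)
    D → G (k = 0.207 min⁻¹)

Beta's reckoned Q of 39.6% stands beside the 39.6% it reached. A neighbour of beta takes 0.850 X per J, with the other charges and the time held, which is above the crossing of 0.625. The same quadratic with the sharing ratio of 5.48 gives Z at 16.2%, Q at 52.6% and J at 31.2%. That flask ends with Q largest at 52.6%, Z at 15.6% and J at 32%, and 1.51% of its X is left after 2.00 h.

The numbers in the tables come from a simulation for substances that don't exist; noise was put on by code.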